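**Strategy.** Atoms are numbered as in geranylgeraniol (C1 = CH2OH, C19 = the CH2OAc carbon on C7, oxolane ring = O–C12–C13–C14–C15). The oxolane hides an aldol: once C12 is a ketone, the C14 carbinol is β to it and the tertiary C15 oxygen is γ. A reagent-controlled boron aldol of the methyl ketone (R)-6-bromo-3-methylhexan-2-one (C8–C13, from (R)-β-citronellene) with 2-methyl-2-(trimethylsilyloxy)propanal, finished by acid methanolysis in the same flask, forms C13–C14 and O–C12 as a cyclic methyl ketal and sets C14. Ionic reduction then sets C12 under matched control by C11 and C14. Copper-catalysed anti-carbomagnesiation of propargyl alcohol and a B-alkyl Suzuki coupling complete the chain.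

Key step: step 6

Remark: (R)-β-citronellene and (2E)-3-methylpent-2-en-4-yn-1-ol are taken as commercial single isomers.
Remark: (−)-Ipc2BCl is assumed to direct a methyl ketone enolate to the re face of aldehyde 7 (giving 14R), by analogy with related methyl ketone aldols; if a trial shows the opposite sense, the enantiomeric reagent is used.

**Step 1**
Reactants: 1 (R)-3,7-dimethylocta-1,6-diene ((R)-β-citronellene)
Product: 2 (R)-4-methylhex-5-en-1-ol
Conditions: O3 (1 equiv, Sudan Red 7B end point), CH2Cl2/MeOH, −78 °C; then NaBH4, −78 °C to rt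
Reagents that add atoms: ozone, [O-][O+]=O
Why: Chemoselective ozonolysis with reductive work-up, in which the electron-rich trisubstituted alkene should be cleaved much faster than the terminal vinyl group and the C11 stereocentre is not involved.

**Step 2**
Reactants: 2 (R)-4-methylhex-5-en-1-ol
Product: 3 (R)-6-bromo-3-methylhex-1-ene
Conditions: CBr4, PPh3, CH2Cl2, 0 °C
Reagents that add atoms: tetrabromomethane, BrC(Br)(Br)Br
Why: Appel reaction, in which the alkoxyphosphonium ion of the primary alcohol is displaced by bromide while the alkene and C11 take no part.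

**Step 3**
Reactants: 3 (R)-6-bromo-3-methylhex-1-ene
Product: 4 (R)-6-bromo-3-methylhexan-2-one
Conditions: PdCl2 (10 mol %), CuCl, O2 (1 atm), DMF/H2O 7:1, rt
Reagents that add atoms: water, O
Why: Tsuji–Wacker oxidation, in which Markovnikov hydroxypalladation of the terminal alkene and β-hydride elimination give the methyl ketone, the alkyl bromide is inert and C11 is expected to keep its configuration under these near-neutral conditions.

**Step 4**
Reactants: 5 methyl 2-hydroxy-2-methylpropanoate
Product: 6 methyl 2-methyl-2-(trimethylsilyloxy)propanoate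
Conditions: TMSCl, imidazole, CH2Cl2, rt
Reagents that add atoms: chlorotrimethylsilane, C[Si](C)(C)Cl
Why: Silyl ether formation at the tertiary alcohol with the small trimethylsilyl group masks the hydroxyl for the hydride and boron steps and is labile enough to be lost again in step 6.

**Step 5**
Reactants: 6 methyl 2-methyl-2-(trimethylsilyloxy)propanoate
Product: 7 2-methyl-2-(trimethylsilyloxy)propanal
Conditions: iBu2AlH (1.05 equiv), CH2Cl2, −78 °C; aq. potassium sodium tartrate
Reagents that add atoms: none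
Why: Partial reduction of an ester with a dialkylaluminium hydride, in which the α-oxygenated tetrahedral aluminium hemiacetal is stable at −78 °C and collapses to the aldehyde only on work-up.

**Step 6**
Reactants: 4 (R)-6-bromo-3-methylhexan-2-one; 7 2-methyl-2-(trimethylsilyloxy)propanal
Product: 11 (3R)-5-[(2R)-5-bromopentan-2-yl]-5-methoxy-2,2-dimethyloxolan-3-ol (both anomers at C12), via enol borinate 8 (not isolated), via boron aldolate 9 (not isolated), via dihydroxy ketone 10 (not isolated)
Conditions: (−)-B-chlorodiisopinocampheylborane ((−)-Ipc2BCl), Et3N, Et2O, −78 to 0 °C; 7, −78 to −20 °C; then 1.25 M HCl in MeOH, 0 °C to rt (same flask)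
Reagents that add atoms: methanol, CO
Why: The bulky chloroborane with Et3N should enolise 4 kinetically at the C13 methyl group and not at the C11 methine, and the enol borinate 8 adds to aldehyde 7 through a cyclic boron aldol transition state to make C13–C14 (aldolate 9). Acid methanolysis then cleaves the B–O and Si–O bonds, the freed C15 hydroxyl of 10 adds to the C12 carbonyl (5-exo-trig), and the hemiketal is fixed as the methyl ketal, which makes O–C12 and closes the oxolane ring. The closest known reaction types are the Ipc-boron aldol reaction of methyl ketones and the acid-catalysed cycloketalisation of γ-hydroxy ketones. C14 is controlled by the reagent, whose isopinocampheyl ligands direct the enolate to the re face of the aldehyde (14R), whereas C12 forms as both anomers, which is harmless because step 7 resets it. The step needs regioselective enolisation and facial selectivity at the aldehyde, and these are secured by the unhindered methyl group opposite a branched α′ carbon and by the chiral boron ligands, while the gem-dimethyl group at C15 favours ring closure.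

**Step 7**
Reactants: 11 (3R)-5-[(2R)-5-bromopentan-2-yl]-5-methoxy-2,2-dimethyloxolan-3-ol
Product: 12 (3R,5S)-5-[(2R)-5-bromopentan-2-yl]-2,2-dimethyloxolan-3-ol
Conditions: Et3SiH, BF3·OEt2, CH2Cl2, −78 to −40 °C
Reagents that add atoms: none
Why: Ionic reduction of a cyclic ketal, in which BF3 ionises the C12–OMe bond to the five-membered oxocarbenium ion and hydride should enter on the inside face cis to the C14 oxygen, which is also the Felkin–Anh face with respect to C11, so that the side chain ends trans to the hydroxyl and C12 (C5 of the oxolane) is S.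

**Step 8**
Reactants: 12 (3R,5S)-5-[(2R)-5-bromopentan-2-yl]-2,2-dimethyloxolan-3-ol
Product: 13 {[(3R,5S)-5-[(2R)-5-bromopentan-2-yl]-2,2-dimethyloxolan-3-yl]oxy}triethylsilane
Conditions: TESOTf, 2,6-lutidine, CH2Cl2, −78 to 0 °C
Reagents that add atoms: triethylsilyl trifluoromethanesulfonate, CC[Si](CC)(CC)OS(=O)(=O)C(F)(F)F
Why: Silyl ether formation with the reactive triflate is chosen because the C14 hydroxyl is flanked by the quaternary C15, and it protects this alcohol for the organomagnesium and acylation steps.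

**Step 9**
Reactants: 13 {[(3R,5S)-5-[(2R)-5-bromopentan-2-yl]-2,2-dimethyloxolan-3-yl]oxy}triethylsilane; 14 prop-2-yn-1-ol
Product: 18 (2Z)-2-{(4R)-4-[(2S,4R)-5,5-dimethyl-4-(triethylsilyloxy)oxolan-2-yl]pentyl}-3-iodoprop-2-en-1-ol, via Grignard reagent 15 (not isolated), via magnesium alkoxide 16 (not isolated), via alkenylmagnesium chelate 17 (not isolated)
Conditions: 13, Mg, THF, 50 °C; separately 14 (1.5 equiv), EtMgBr (1.5 equiv), THF, −20 °C; combine, CuI (10 mol %), −10 °C to rt; I2, −78 to 0 °C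
Reagents that add atoms: iodine, II
Why: Magnesium insertion gives the Grignard reagent, which should add to the magnesium alkoxide of propargyl alcohol by copper-catalysed anti-carbomagnesiation through a five-membered alkenylmagnesium chelate, so that iodinolysis with retention gives only the Z-iodoalkene with iodine cis to CH2OH, which is the C6=C7 geometry of the target.

**Step 10**
Reactants: 19 (2E)-3-methylpent-2-en-4-yn-1-ol
Product: 20 tert-butyl(dimethyl){[(2E)-3-methylpent-2-en-4-yn-1-yl]oxy}silane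
Conditions: TBSCl, imidazole, DMF, 0 °C to rt
Reagents that add atoms: tert-butyl(chloro)dimethylsilane, CC(C)(C)[Si](C)(C)Cl
Why: Standard silyl ether formation protects the C1 hydroxyl, which must stay distinguishable from the C19 hydroxyl that is acetylated later.

**Step 11**
Reactants: 20 tert-butyl(dimethyl){[(2E)-3-methylpent-2-en-4-yn-1-yl]oxy}silane
Product: 21 tert-butyl(dimethyl){[(2E)-3-methylpenta-2,4-dien-1-yl]oxy}silane
Conditions: H2 (1 atm), Pd/CaCO3 poisoned with Pb(OAc)2, quinoline, hexane, rt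
Reagents that add atoms: none
Why: Semi-hydrogenation of the terminal alkyne on the poisoned palladium catalyst should stop at the diene and leave the E trisubstituted alkene unchanged.

**Step 12**
Reactants: 21 tert-butyl(dimethyl){[(2E)-3-methylpenta-2,4-dien-1-yl]oxy}silane; 18 (2Z)-2-{(4R)-4-[(2S,4R)-5,5-dimethyl-4-(triethylsilyloxy)oxolan-2-yl]pentyl}-3-iodoprop-2-en-1-ol
Product: 23 (2Z,6E)-8-(tert-butyldimethylsilyloxy)-2-{(4R)-4-[(2S,4R)-5,5-dimethyl-4-(triethylsilyloxy)oxolan-2-yl]pentyl}-6-methylocta-2,6-dien-1-ol, via alkylborane 22 (not isolated)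
Conditions: 21, 9-BBN-H, THF, 0 °C to rt; then 18, Pd(dppf)Cl2 (5 mol %), AsPh3, Cs2CO3, DMF/H2O, rt
Reagents that add atoms: none
Why: 9-BBN should hydroborate only the monosubstituted vinyl group of diene 21 at its terminus, and the B-alkyl Suzuki–Miyaura coupling joins C5 to C6 with retention of the iodoalkene geometry while tolerating the free hydroxyl.

**Step 13**
Reactants: 23 (2Z,6E)-8-(tert-butyldimethylsilyloxy)-2-{(4R)-4-[(2S,4R)-5,5-dimethyl-4-(triethylsilyloxy)oxolan-2-yl]pentyl}-6-methylocta-2,6-dien-1-ol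
Product: 24 (2Z,6E)-8-(tert-butyldimethylsilyloxy)-2-{(4R)-4-[(2S,4R)-5,5-dimethyl-4-(triethylsilyloxy)oxolan-2-yl]pentyl}-6-methylocta-2,6-dien-1-yl acetate
Conditions: Ac2O, pyridine, DMAP (cat.), CH2Cl2, 0 °C
Reagents that add atoms: acetic anhydride, CC(=O)OC(C)=O
Why: DMAP-catalysed esterification of the only free hydroxyl installs the C19 acetate before the silyl ethers are removed.

**Step 14**
Reactants: 24 (2Z,6E)-8-(tert-butyldimethylsilyloxy)-2-{(4R)-4-[(2S,4R)-5,5-dimethyl-4-(triethylsilyloxy)oxolan-2-yl]pentyl}-6-methylocta-2,6-dien-1-yl acetate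
Product: 25 (2Z,6E)-8-hydroxy-2-{(4R)-4-[(2S,4R)-4-hydroxy-5,5-dimethyloxolan-2-yl]pentyl}-6-methylocta-2,6-dien-1-yl acetate (CNP0295947.1)
Conditions: HF·pyridine, pyridine, THF, 0 °C to rt
Reagents that add atoms: none
Why: Fluoride-mediated desilylation under buffered conditions should cleave both silyl ethers and leave the allylic acetate and the alkenes untouched.

**Compound list**

1 | (R)-3,7-dimethylocta-1,6-diene | CC(C)=CCC[C@@H](C)C=C | starting material
2 | (R)-4-methylhex-5-en-1-ol | OCCC[C@@H](C)C=C | intermediate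
3 | (R)-6-bromo-3-methylhex-1-ene | BrCCC[C@@H](C)C=C | intermediate
4 | (R)-6-bromo-3-methylhexan-2-one | BrCCC[C@@H](C)C(C)=O | intermediate
5 | methyl 2-hydroxy-2-methylpropanoate | COC(=O)C(C)(C)O | starting material
6 | methyl 2-methyl-2-(trimethylsilyloxy)propanoate | COC(=O)C(C)(C)O[Si](C)(C)C | intermediate
7 | 2-methyl-2-(trimethylsilyloxy)propanal | O=CC(C)(C)O[Si](C)(C)C | intermediate
8 | diisopinocampheylboron enolate of 4 (enol borinate at C13) | BrCCC[C@@H](C)C(=C)OB([C@@H]1C[C@@H]2C[C@H]([C@H]1C)C2(C)C)[C@@H]1C[C@@H]2C[C@H]([C@H]1C)C2(C)C | intermediate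
9 | diisopinocampheylboron aldolate of (4R,7R)-1-bromo-7-hydroxy-4,8-dimethyl-8-(trimethylsilyloxy)nonan-5-one | BrCCC[C@@H](C)C(=O)C[C@@H](OB([C@@H]1C[C@@H]2C[C@H]([C@H]1C)C2(C)C)[C@@H]1C[C@@H]2C[C@H]([C@H]1C)C2(C)C)C(C)(C)O[Si](C)(C)C | intermediate
10 | (4R,7R)-1-bromo-7,8-dihydroxy-4,8-dimethylnonan-5-one | BrCCC[C@@H](C)C(=O)C[C@@H](O)C(C)(C)O | intermediate
11 | (3R)-5-[(2R)-5-bromopentan-2-yl]-5-methoxy-2,2-dimethyloxolan-3-ol (both anomers) | BrCCC[C@@H](C)C1(OC)C[C@@H](O)C(C)(C)O1 | intermediate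
12 | (3R,5S)-5-[(2R)-5-bromopentan-2-yl]-2,2-dimethyloxolan-3-ol | BrCCC[C@@H](C)[C@@H]1C[C@@H](O)C(C)(C)O1 | intermediate
13 | {[(3R,5S)-5-[(2R)-5-bromopentan-2-yl]-2,2-dimethyloxolan-3-yl]oxy}triethylsilane | BrCCC[C@@H](C)[C@@H]1C[C@@H](O[Si](CC)(CC)CC)C(C)(C)O1 | intermediate
14 | prop-2-yn-1-ol | C#CCO | starting material
15 | bromo{(4R)-4-[(2S,4R)-5,5-dimethyl-4-(triethylsilyloxy)oxolan-2-yl]pentyl}magnesium | Br[Mg]CCC[C@@H](C)[C@@H]1C[C@@H](O[Si](CC)(CC)CC)C(C)(C)O1 | intermediate
16 | bromomagnesium prop-2-yn-1-olate | C#CCO[Mg]Br | intermediate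
17 | 4-substituted 2,5-dihydro-1,2-oxamagnesole (cyclic alkenylmagnesium alkoxide, Mg on C6) | [Mg]1OCC(=C1)CCC[C@@H](C)[C@@H]1C[C@@H](O[Si](CC)(CC)CC)C(C)(C)O1 | intermediate
18 | (2Z)-2-{(4R)-4-[(2S,4R)-5,5-dimethyl-4-(triethylsilyloxy)oxolan-2-yl]pentyl}-3-iodoprop-2-en-1-ol | OC/C(=C\I)CCC[C@@H](C)[C@@H]1C[C@@H](O[Si](CC)(CC)CC)C(C)(C)O1 | intermediate
19 | (2E)-3-methylpent-2-en-4-yn-1-ol | C#C/C(C)=C/CO | starting material
20 | tert-butyl(dimethyl){[(2E)-3-methylpent-2-en-4-yn-1-yl]oxy}silane | C#C/C(C)=C/CO[Si](C)(C)C(C)(C)C | intermediate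
21 | tert-butyl(dimethyl){[(2E)-3-methylpenta-2,4-dien-1-yl]oxy}silane | C=C/C(C)=C/CO[Si](C)(C)C(C)(C)C | intermediate
22 | 9-[(3E)-5-(tert-butyldimethylsilyloxy)-3-methylpent-3-en-1-yl]-9-borabicyclo[3.3.1]nonane | CC(C)(C)[Si](C)(C)OC/C=C(C)/CCB1C2CCCC1CCC2 | intermediate
23 | (2Z,6E)-8-(tert-butyldimethylsilyloxy)-2-{(4R)-4-[(2S,4R)-5,5-dimethyl-4-(triethylsilyloxy)oxolan-2-yl]pentyl}-6-methylocta-2,6-dien-1-ol | OC/C(=C\CC/C(C)=C/CO[Si](C)(C)C(C)(C)C)CCC[C@@H](C)[C@@H]1C[C@@H](O[Si](CC)(CC)CC)C(C)(C)O1 | intermediate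
24 | (2Z,6E)-8-(tert-butyldimethylsilyloxy)-2-{(4R)-4-[(2S,4R)-5,5-dimethyl-4-(triethylsilyloxy)oxolan-2-yl]pentyl}-6-methylocta-2,6-dien-1-yl acetate | CC(=O)OC/C(=C\CC/C(C)=C/CO[Si](C)(C)C(C)(C)C)CCC[C@@H](C)[C@@H]1C[C@@H](O[Si](CC)(CC)CC)C(C)(C)O1 | intermediate
25 | (2Z,6E)-8-hydroxy-2-{(4R)-4-[(2S,4R)-4-hydroxy-5,5-dimethyloxolan-2-yl]pentyl}-6-methylocta-2,6-dien-1-yl acetate | CC(=O)OC/C(=C\CC/C(C)=C/CO)CCC[C@@H](C)[C@@H]1C[C@@H](O)C(C)(C)O1 | target

**Step count.** Total: 14 steps. Longest linear sequence: 10 steps (1, 2, 3, 6, 7, 8, 9, 12, 13, 14).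

**Steps most likely to fail**

Step 6. The hindered α-quaternary aldehyde may add slowly and the reagent may give poor facial selectivity at C14, or the ketalisation may stay incomplete. Fallback: starting from 4, the kinetic lithium enolate (LiN(SiMe3)2, THF, −78 °C) is acylated with ester 6 in a crossed Claisen condensation to give (6R)-9-bromo-2,6-dimethyl-2-(trimethylsilyloxy)nonane-3,5-dione F1. Aqueous HCl in THF removes the silyl group and cyclodehydrates it to 5-[(2R)-5-bromopentan-2-yl]-2,2-dimethylfuran-3(2H)-one F2, which again makes C13–C14 and O–C12 in one flask. Corey–Bakshi–Shibata reduction (BH3·SMe2, (S)-2-methyl-CBS-oxazaborolidine, chosen on the assumption that the quaternary C15 side acts as the large group) should give (3R)-5-[(2R)-5-bromopentan-2-yl]-2,2-dimethyl-2,3-dihydrofuran-3-ol F3. Hydroxyl-directed hydrogenation with [Ir(cod)(PCy3)(py)]PF6 then adds hydrogen cis to the C14 hydroxyl and comes back to the route at 12.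

Step 7. Hydride delivery to the oxocarbenium ion may lose facial selectivity, or the ion may lose a proton to an enol ether, with elimination or epimerisation at C11. Fallback: starting from 10 (isolated when the aldol mixture of step 6 is quenched with aqueous instead of methanolic HCl), hydroxyl-directed Evans–Saksena reduction (Me4NBH(OAc)3, MeCN/AcOH, −20 °C) should give the 1,3-anti triol (4R,5R,7R)-1-bromo-4,8-dimethylnonane-5,7,8-triol F4. Mitsunobu cyclodehydration (PPh3, DIAD, THF) then activates the less hindered C12 hydroxyl and lets the tertiary C15 hydroxyl displace it with inversion (5-exo-tet), which comes back to the route at 12 with C12 as S.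

Step 9. The Grignard reagent may be protonated by the alkyne C–H of the excess alkoxide, or the carbometalation may stall, so that the advanced fragment is lost as the alkane. Fallback: starting from 13, the sodium salt of ethyl 2-(diphenoxyphosphoryl)acetate is alkylated (NaH, NaI, DMSO) to give ethyl (6R)-2-(diphenoxyphosphoryl)-6-[(2S,4R)-5,5-dimethyl-4-(triethylsilyloxy)oxolan-2-yl]heptanoate F5. Separately, geraniol is silylated (TBSCl, imidazole) to tert-butyl{[(2E)-3,7-dimethylocta-2,6-dien-1-yl]oxy}dimethylsilane F6, and its distal alkene is cleaved with ozone (1 equiv, then Me2S) to (4E)-6-(tert-butyldimethylsilyloxy)-4-methylhex-4-enal F7. A Z-selective Horner–Wadsworth–Emmons reaction of the diaryl phosphonate (NaH, THF, −78 to 0 °C) joins the two as ethyl (2Z,6E)-8-(tert-butyldimethylsilyloxy)-2-{(4R)-4-[(2S,4R)-5,5-dimethyl-4-(triethylsilyloxy)oxolan-2-yl]pentyl}-6-methylocta-2,6-dienoate F8, and reduction with iBu2AlH comes back to the route at 23.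

**Further compounds**

F1 | step 6 | (6R)-9-bromo-2,6-dimethyl-2-(trimethylsilyloxy)nonane-3,5-dione | BrCCC[C@@H](C)C(=O)CC(=O)C(C)(C)O[Si](C)(C)C
F2 | step 6 | 5-[(2R)-5-bromopentan-2-yl]-2,2-dimethylfuran-3(2H)-one | BrCCC[C@@H](C)C1=CC(=O)C(C)(C)O1
F3 | step 6 | (3R)-5-[(2R)-5-bromopentan-2-yl]-2,2-dimethyl-2,3-dihydrofuran-3-ol | BrCCC[C@@H](C)C1=C[C@@H](O)C(C)(C)O1
F4 | step 7 | (4R,5R,7R)-1-bromo-4,8-dimethylnonane-5,7,8-triol | BrCCC[C@@H](C)[C@H](O)C[C@@H](O)C(C)(C)O
F5 | step 9 | ethyl (6R)-2-(diphenoxyphosphoryl)-6-[(2S,4R)-5,5-dimethyl-4-(triethylsilyloxy)oxolan-2-yl]heptanoate (both epimers at C2) | CCOC(=O)C(CCC[C@@H](C)[C@@H]1C[C@@H](O[Si](CC)(CC)CC)C(C)(C)O1)P(=O)(Oc1ccccc1)Oc1ccccc1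
F6 | step 9 | tert-butyl{[(2E)-3,7-dimethylocta-2,6-dien-1-yl]oxy}dimethylsilane | CC(C)=CCC/C(C)=C/CO[Si](C)(C)C(C)(C)C
F7 | step 9 | (4E)-6-(tert-butyldimethylsilyloxy)-4-methylhex-4-enal | O=CCC/C(C)=C/CO[Si](C)(C)C(C)(C)C
F8 | step 9 | ethyl (2Z,6E)-8-(tert-butyldimethylsilyloxy)-2-{(4R)-4-[(2S,4R)-5,5-dimethyl-4-(triethylsilyloxy)oxolan-2-yl]pentyl}-6-methylocta-2,6-dienoate | CCOC(=O)/C(=C\CC/C(C)=C/CO[Si](C)(C)C(C)(C)C)CCC[C@@H](C)[C@@H]1C[C@@H](O[Si](CC)(CC)CC)C(C)(C)O1
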